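**Plan**

1. Cuts: after the six benzyl ethers, the lower pyran ring is cut at O1–C2 and C3–C4 (with the C3 hydroxyl traded for a C3 formyl group on a C3=C4 double bond). This gives a salicylaldehyde carrying the upper unit plus 3,4-bis(benzyloxy)cinnamaldehyde. Then the CHO–C4a bond is cut, then the interflavan bond C4(upper)–C6(lower), giving resorcinol and a 4-acetoxyflavan from (+)-fustin.
2. Forward: fustin supplies rings A, B and C of the upper unit. Resorcinol is bonded to C4 and becomes lower ring A; it is formylated at the future C4a and benzylated at the future 7-oxygen. Step 8 closes the lower pyran ring last and brings lower ring B with it. Steps 9–11 turn the formyl group into the C3 hydroxyl, saturate C3=C4 and remove the benzyl groups.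
3. Enabling feature: in the lower unit O1 sits on C8a, ortho to C4a, which carries C4. With C4 as a formyl carbon, lower ring A is a salicylaldehyde whose phenol oxygen and aldehyde carbon are the 1,3-placed nucleophile and electrophile that a β-aryl enal (C2, C3, ring B) needs for an oxa-Michael/aldol annulation.
4. Stereochemistry: upper C2 and C3 are bought with fustin. Upper C4 is set by attack anti to the participating 3-acetoxy group. Lower C2 is set by the chiral amine catalyst in step 8. Lower C3 is relayed from C2 by hydrogenation anti to the C2 aryl group.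

Key step: step 8

Assumption: natural (+)-fustin, the (2R,3R)-dihydroflavonol, is taken as purchasable in enantiopure form; the target is read as upper unit 2R,3S with the C4 aryl bond trans to the 3-hydroxyl, and lower unit 2S,3S, 2,3-cis.

**Route**

Step 1
Reactants: 1 (+)-fustin
Product: 2 7,3',4'-tri-O-benzylfustin
Conditions: BnBr (3.3 equiv), K2CO3, DMF, rt
Reagents that add atoms: benzyl bromide, BrCc1ccccc1
Why: Williamson ether synthesis: K2CO3 deprotonates the three phenols but not the C3 alcohol, so only the phenols are benzylated, and the mild base at room temperature should leave the (2R,3R) centres in place.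

Step 2
Reactants: 2 7,3',4'-tri-O-benzylfustin
Product: 3 7,3',4'-tri-O-benzylmollisacacidin
Conditions: NaBH4, THF/EtOH (1:1), 0 °C
Reagents that add atoms: none
Why: Borohydride reduction of the aryl ketone should give mainly the 3,4-trans diol (4R); this centre is ionised again in step 4, so its configuration is not critical.

Step 3
Reactants: 3 7,3',4'-tri-O-benzylmollisacacidin
Product: 4 3,4-di-O-acetyl-7,3',4'-tri-O-benzylmollisacacidin
Conditions: Ac2O, pyridine, DMAP (cat.), CH2Cl2, rt
Reagents that add atoms: acetic anhydride, CC(=O)OC(C)=O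
Why: DMAP-catalysed acylation of both secondary alcohols with retention makes the C4 oxygen a leaving group and puts the directing acetoxy group on C3.

Step 4
Reactants: 4 3,4-di-O-acetyl-7,3',4'-tri-O-benzylmollisacacidin; 5 resorcinol (5 equiv)
Product: 6 3-O-acetyl-7,3',4'-tri-O-benzyl-4α-(2,4-dihydroxyphenyl)fisetinidol
Conditions: BF3·OEt2 (0.5 equiv), CH2Cl2/1,4-dioxane, −20 to 0 °C
Reagents that add atoms: none
Why: Friedel–Crafts alkylation: the C4 acetate ionises to a benzylic cation stabilised by the 7-benzyloxy group para to C4a, the C3 acetoxy group bridges the β-face as a 1,3-dioxolan-2-ylium ion, and resorcinol attacks through its C4 (para to one hydroxyl, ortho to the other) from the α-face, so the new C4 centre is 3,4-trans (4α).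

Step 5
Reactants: 6 3-O-acetyl-7,3',4'-tri-O-benzyl-4α-(2,4-dihydroxyphenyl)fisetinidol
Product: 8 5-(3-O-acetyl-7,3',4'-tri-O-benzylfisetinidol-4α-yl)-2,4-dihydroxybenzaldehyde, via hydroxymethyl phenol 7 (not isolated)
Conditions: MgCl2, Et3N, (CH2O)n, MeCN, 70 °C; aq. HCl work-up
Reagents that add atoms: formaldehyde (as paraformaldehyde), C=O
Why: Casnati–Skattebøl ortho-formylation: the magnesium phenoxide delivers formaldehyde to the open ortho carbon that is also para to the second hydroxyl (the future C4a) rather than to the hindered carbon between the two hydroxyls, and a second formaldehyde oxidises the hydroxymethyl group by hydride transfer; rings without a free phenol do not react.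

Step 6
Reactants: 8 5-(3-O-acetyl-7,3',4'-tri-O-benzylfisetinidol-4α-yl)-2,4-dihydroxybenzaldehyde
Product: 9 4-(benzyloxy)-5-(3-O-acetyl-7,3',4'-tri-O-benzylfisetinidol-4α-yl)-2-hydroxybenzaldehyde
Conditions: BnBr (1.1 equiv), KHCO3, DMF, 40 °C
Reagents that add atoms: benzyl bromide, BrCc1ccccc1
Why: Regioselective Williamson etherification: the hydroxyl para to the formyl group is the more acidic one, while the ortho hydroxyl (the future O1) is held in a hydrogen bond to the aldehyde, so a weak base should benzylate only the former.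

Step 7
Reactants: 10 3,4-bis(benzyloxy)benzaldehyde
Product: 11 (E)-3-[3,4-bis(benzyloxy)phenyl]prop-2-enal
Conditions: Ph3P=CHCHO (1.1 equiv), toluene, 80 °C
Reagents that add atoms: (triphenylphosphoranylidene)acetaldehyde, O=CC=P(c1ccccc1)(c1ccccc1)c1ccccc1
Why: Wittig olefination with a stabilised formyl ylide, which should give the (E)-enal.

Step 8
Reactants: 9 4-(benzyloxy)-5-(3-O-acetyl-7,3',4'-tri-O-benzylfisetinidol-4α-yl)-2-hydroxybenzaldehyde; 11 (E)-3-[3,4-bis(benzyloxy)phenyl]prop-2-enal (1.5 equiv)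
Product: 13 (2S)-7-(benzyloxy)-2-[3,4-bis(benzyloxy)phenyl]-6-(3-O-acetyl-7,3',4'-tri-O-benzylfisetinidol-4α-yl)-2H-chromene-3-carbaldehyde, via oxa-Michael adduct 12 (not isolated)
Conditions: (R)-2-[diphenyl(trimethylsilyloxy)methyl]pyrrolidine (20 mol%), 2-nitrobenzoic acid (20 mol%), 4 Å molecular sieves, toluene, rt
Reagents that add atoms: none
Why: This is the amine-catalysed domino oxa-Michael/aldol condensation known for salicylaldehydes and cinnamaldehydes: the catalyst and 11 form an (E)-iminium ion, the phenol oxygen of 9 (future O1) adds to its β-carbon (future C2), the resulting enamine attacks the neighbouring formyl carbon (future C4), and loss of water and catalyst gives the conjugated enal. The lower pyran ring closes in the aldol event, a 6-exo-trig attack of the enamine α-carbon (C3) on the aldehyde, so O1–C2 and C3–C4 are both made in one operation and lower ring B arrives with them. The one new stereocentre, C2, is set in the oxa-Michael step by the catalyst: the diphenyl(silyloxy)methyl group of the (R)-pyrrolidine shields the Si face of the iminium β-carbon, the phenol adds to the Re face, and C2 should become S; the distant centres of the upper unit are not expected to override this. The step needs reaction at one phenol and one ring size only, and the substrate secures both, because the 7-oxygen is benzylated and only the hydroxyl ortho to the formyl group can follow the conjugate addition with a six-membered aldol closure. The C3 formyl group and the C3=C4 double bond are helpers that are exchanged for the C3 hydroxyl and two hydrogens in steps 9 and 10.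

Step 9
Reactants: 13 (2S)-2H-chromene-3-carbaldehyde
Product: 14 (2S)-7-(benzyloxy)-2-[3,4-bis(benzyloxy)phenyl]-6-(3-O-acetyl-7,3',4'-tri-O-benzylfisetinidol-4α-yl)-2H-chromen-3-yl formate
Conditions: mCPBA (1.1 equiv), CH2Cl2, 0 °C
Reagents that add atoms: 3-chloroperoxybenzoic acid, O=C(OO)c1cccc(Cl)c1
Why: Baeyer–Villiger oxidation of an α-substituted β-aryl enal: in the Criegee adduct the electron-rich alkenyl carbon C3 should migrate in preference to hydrogen, which puts oxygen on C3 as an enol formate without touching C2.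

Step 10
Reactants: 14 (2S)-2H-chromen-3-yl formate
Product: 16 upper 7,3',4'-tri-O-benzyl, lower 7,3',4'-tri-O-benzyl derivative of the target, via cis-formate 15 (not isolated)
Conditions: H2 (4 atm), [Ir(cod)(PCy3)(py)]PF6 (5 mol%), CH2Cl2, rt; then K2CO3 (cat.), MeOH, rt
Reagents that add atoms: none
Why: Homogeneous hydrogenation of a cyclic enol ester followed by transesterification: the C2 aryl group should sit pseudo-axial next to the C3 formyloxy group and block its face of the C3=C4 bond, so hydrogen adds from the other face and the new C3 centre is S (3-oxygen cis to the 2-aryl group); methanolysis then frees both C3 hydroxyls, and the benzyl ethers are stable to both operations.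

Step 11
Reactants: 16 hexa-O-benzyl dimer
Product: 17 target
Conditions: H2 (1 atm), Pd(OH)2/C, THF/MeOH (1:1), rt
Reagents that add atoms: none
Why: Hydrogenolysis of the six benzyl ethers; the benzylic C2–O1 and C4–aryl bonds of flavan-3-ols are expected to survive if the reaction is stopped at full debenzylation, and no stereocentre is touched.

**Compound list**

1 | (+)-fustin, (2R,3R)-2-(3,4-dihydroxyphenyl)-3,7-dihydroxychroman-4-one | Oc1ccc2c(c1)O[C@H](c1ccc(O)c(O)c1)[C@@H](O)C2=O | starting material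
2 | 7,3',4'-tri-O-benzylfustin, (2R,3R)-7-(benzyloxy)-2-[3,4-bis(benzyloxy)phenyl]-3-hydroxychroman-4-one | c1ccccc1COc1ccc2c(c1)O[C@H](c1ccc(OCc3ccccc3)c(OCc3ccccc3)c1)[C@@H](O)C2=O | intermediate
3 | 7,3',4'-tri-O-benzylmollisacacidin, (2R,3S,4R)-7-(benzyloxy)-2-[3,4-bis(benzyloxy)phenyl]chromane-3,4-diol (2,3-trans-3,4-trans) | c1ccccc1COc1ccc2c(c1)O[C@H](c1ccc(OCc3ccccc3)c(OCc3ccccc3)c1)[C@@H](O)[C@@H]2O | intermediate
4 | 3,4-di-O-acetate of 3 (same spatial arrangement, 2,3-trans-3,4-trans) | c1ccccc1COc1ccc2c(c1)O[C@H](c1ccc(OCc3ccccc3)c(OCc3ccccc3)c1)[C@@H](OC(C)=O)[C@@H]2OC(C)=O | intermediate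
5 | resorcinol (benzene-1,3-diol) | Oc1cccc(O)c1 | starting material
6 | 3-O-acetyl-7,3',4'-tri-O-benzyl-4α-(2,4-dihydroxyphenyl)fisetinidol (2R,3S; C4 aryl trans to the 3-acetoxy group) | c1ccccc1COc1ccc2c(c1)O[C@H](c1ccc(OCc3ccccc3)c(OCc3ccccc3)c1)[C@@H](OC(C)=O)[C@@H]2c1ccc(O)cc1O | intermediate
7 | 6 with a hydroxymethyl group at C5 of the dihydroxyphenyl ring (ortho to the 4-hydroxyl, para to the 2-hydroxyl) | c1ccccc1COc1ccc2c(c1)O[C@H](c1ccc(OCc3ccccc3)c(OCc3ccccc3)c1)[C@@H](OC(C)=O)[C@@H]2c1cc(CO)c(O)cc1O | intermediate (not isolated)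
8 | 5-(3-O-acetyl-7,3',4'-tri-O-benzylfisetinidol-4α-yl)-2,4-dihydroxybenzaldehyde | c1ccccc1COc1ccc2c(c1)O[C@H](c1ccc(OCc3ccccc3)c(OCc3ccccc3)c1)[C@@H](OC(C)=O)[C@@H]2c1cc(C=O)c(O)cc1O | intermediate
9 | 4-(benzyloxy)-5-(3-O-acetyl-7,3',4'-tri-O-benzylfisetinidol-4α-yl)-2-hydroxybenzaldehyde | c1ccccc1COc1ccc2c(c1)O[C@H](c1ccc(OCc3ccccc3)c(OCc3ccccc3)c1)[C@@H](OC(C)=O)[C@@H]2c1cc(C=O)c(O)cc1OCc1ccccc1 | intermediate
10 | 3,4-bis(benzyloxy)benzaldehyde | O=Cc1ccc(OCc2ccccc2)c(OCc2ccccc2)c1 | starting material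
11 | (E)-3-[3,4-bis(benzyloxy)phenyl]prop-2-enal | O=C/C=C/c1ccc(OCc2ccccc2)c(OCc2ccccc2)c1 | intermediate
12 | oxa-Michael adduct, (3R)-3-[3,4-bis(benzyloxy)phenyl]-3-[5-(benzyloxy)-2-formyl-4-(3-O-acetyl-7,3',4'-tri-O-benzylfisetinidol-4α-yl)phenoxy]propanal (held as its enamine with the catalyst; same spatial arrangement as C2 of 13) | c1ccccc1COc1ccc2c(c1)O[C@H](c1ccc(OCc3ccccc3)c(OCc3ccccc3)c1)[C@@H](OC(C)=O)[C@@H]2c1cc(C=O)c(cc1OCc1ccccc1)O[C@@H](c1ccc(OCc3ccccc3)c(OCc3ccccc3)c1)CC=O | intermediate (not isolated)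
13 | (2S)-7-(benzyloxy)-2-[3,4-bis(benzyloxy)phenyl]-6-(3-O-acetyl-7,3',4'-tri-O-benzylfisetinidol-4α-yl)-2H-chromene-3-carbaldehyde | c1ccccc1COc1ccc2c(c1)O[C@H](c1ccc(OCc3ccccc3)c(OCc3ccccc3)c1)[C@@H](OC(C)=O)[C@@H]2c1cc2c(cc1OCc1ccccc1)O[C@@H](c1ccc(OCc3ccccc3)c(OCc3ccccc3)c1)C(C=O)=C2 | intermediate
14 | (2S)-7-(benzyloxy)-2-[3,4-bis(benzyloxy)phenyl]-6-(3-O-acetyl-7,3',4'-tri-O-benzylfisetinidol-4α-yl)-2H-chromen-3-yl formate | c1ccccc1COc1ccc2c(c1)O[C@H](c1ccc(OCc3ccccc3)c(OCc3ccccc3)c1)[C@@H](OC(C)=O)[C@@H]2c1cc2c(cc1OCc1ccccc1)O[C@@H](c1ccc(OCc3ccccc3)c(OCc3ccccc3)c1)C(OC=O)=C2 | intermediate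
15 | (2S,3S)-7-(benzyloxy)-2-[3,4-bis(benzyloxy)phenyl]-6-(3-O-acetyl-7,3',4'-tri-O-benzylfisetinidol-4α-yl)chroman-3-yl formate (2,3-cis) | c1ccccc1COc1ccc2c(c1)O[C@H](c1ccc(OCc3ccccc3)c(OCc3ccccc3)c1)[C@@H](OC(C)=O)[C@@H]2c1cc2c(cc1OCc1ccccc1)O[C@@H](c1ccc(OCc3ccccc3)c(OCc3ccccc3)c1)[C@@H](OC=O)C2 | intermediate (not isolated)
16 | upper 7,3',4'-tri-O-benzyl, lower 7,3',4'-tri-O-benzyl derivative of the target (upper 2R,3S, 4α; lower 2S,3S) | c1ccccc1COc1ccc2c(c1)O[C@H](c1ccc(OCc3ccccc3)c(OCc3ccccc3)c1)[C@@H](O)[C@@H]2c1cc2c(cc1OCc1ccccc1)O[C@@H](c1ccc(OCc3ccccc3)c(OCc3ccccc3)c1)[C@@H](O)C2 | intermediate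
17 | target (upper 2R,3S, 4α; lower 2S,3S) | Oc1ccc2c(c1)O[C@H](c1ccc(O)c(O)c1)[C@@H](O)[C@@H]2c1cc2c(cc1O)O[C@@H](c1ccc(O)c(O)c1)[C@@H](O)C2 | target

**Step count**

Total: 11 steps. Longest linear sequence: 10 steps (steps 1–6 and 8–11).

**Steps most likely to fail**

Step 8. The conjugate addition of a hindered, electron-rich salicylaldehyde to an electron-rich iminium ion may be slow, and reversal of the oxa-Michael step before the aldol closure may erode the facial selectivity at C2. The fallback sets out from 6 and 10 and comes back to the route at 17; it builds both lower centres before the ring is closed.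
- 10 is treated with vinylmagnesium bromide (THF, 0 °C) to give racemic 1-[3,4-bis(benzyloxy)phenyl]prop-2-en-1-ol F1.
- Sharpless kinetic resolution (Ti(OiPr)4, D-(−)-diisopropyl tartrate, tBuOOH 0.55 equiv, 4 Å molecular sieves, CH2Cl2, −20 °C) epoxidises the fast-reacting (S)-alcohol to the erythro epoxy alcohol (1R)-1-[3,4-bis(benzyloxy)phenyl]-1-[(2S)-oxiran-2-yl]methanol F2.
- Mitsunobu etherification (PPh3, DIAD, THF, 0 °C) of the less hindered phenol of 6 (para to the flavanyl group) with F2 inverts the carbinol centre and gives the aryl epoxy ether F3.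
- AuCl3/AgOTf in 1,2-dichloroethane promotes a 6-endo Friedel–Crafts opening of the terminal epoxide by the ring carbon ortho to the ether oxygen and para to the free hydroxyl, closing the lower pyran ring to the 2,3-cis chroman-3-ol F4.
- K2CO3 in MeOH removes the acetate to give the penta-O-benzyl dimer F5, which is debenzylated under the conditions of step 11 to 17.

Step 9. The peracid may epoxidise the electron-rich enol formate as it forms, or hydrogen may migrate in the Criegee adduct so that the acid results. The fallback sets out from 13 and comes back at 16; it exchanges carbon for oxygen by a Curtius degradation and sets C3 by hydride.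
- 13 is oxidised (NaClO2, NaH2PO4, 2-methylbut-2-ene, tBuOH/H2O) to the 2H-chromene-3-carboxylic acid F6.
- (PhO)2P(O)N3 and Et3N in toluene give the acyl azide F7, which on warming to 80 °C rearranges to the alkenyl isocyanate F8.
- Cold aqueous HCl in THF hydrolyses F8 to the flavan-3-one F9.
- LiBH(sBu)3 (THF, −78 °C) adds hydride anti to the C2 aryl group and gives the 2,3-cis alcohol F10.
- K2CO3 in MeOH removes the acetate to give 16.

Step 10. The C2 aryl group may not discriminate the two faces well enough, the trisubstituted enol ester may reduce slowly, or the enol C–O bond may be hydrogenolysed. The fallback sets out from 14 and comes back at 16; it replaces hydrogenation of the enol ester by hydride reduction of the ketone.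
- MeLi (4 equiv, THF, −78 °C) cleaves the formate to the C3–C4 lithium enolate and removes the acetate.
- Protonation with acetic acid at −78 °C gives the flavan-3-one F11 without enolisation toward C2.
- LiBH(sBu)3 (THF, −78 °C) then delivers hydride anti to the C2 aryl group and gives 16 directly.

**Further compounds**

F1 | step 8 | rac-1-[3,4-bis(benzyloxy)phenyl]prop-2-en-1-ol | C=CC(O)c1ccc(OCc2ccccc2)c(OCc2ccccc2)c1
F2 | step 8 | (1R)-1-[3,4-bis(benzyloxy)phenyl]-1-[(2S)-oxiran-2-yl]methanol (erythro) | O[C@H](c1ccc(OCc2ccccc2)c(OCc2ccccc2)c1)[C@H]1OC1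
F3 | step 8 | ether of the 4-hydroxyl of 6 with the inverted benzylic carbon of F2 (benzylic carbon S, oxirane carbon S) | c1ccccc1COc1ccc2c(c1)O[C@H](c1ccc(OCc3ccccc3)c(OCc3ccccc3)c1)[C@@H](OC(C)=O)[C@@H]2c4ccc(O[C@@H](c5ccc(OCc6ccccc6)c(OCc6ccccc6)c5)[C@H]5OC5)cc4O
F4 | step 8 | upper 3-O-acetyl-7,3',4'-tri-O-benzyl, lower 3',4'-di-O-benzyl derivative of the target (lower 7-hydroxyl free) | c1ccccc1COc1ccc2c(c1)O[C@H](c1ccc(OCc3ccccc3)c(OCc3ccccc3)c1)[C@@H](OC(C)=O)[C@@H]2c1cc2c(cc1O)O[C@@H](c1ccc(OCc3ccccc3)c(OCc3ccccc3)c1)[C@@H](O)C2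
F5 | step 8 | upper 7,3',4'-tri-O-benzyl, lower 3',4'-di-O-benzyl derivative of the target | c1ccccc1COc1ccc2c(c1)O[C@H](c1ccc(OCc3ccccc3)c(OCc3ccccc3)c1)[C@@H](O)[C@@H]2c1cc2c(cc1O)O[C@@H](c1ccc(OCc3ccccc3)c(OCc3ccccc3)c1)[C@@H](O)C2
F6 | step 9 | (2S)-2H-chromene-3-carboxylic acid corresponding to 13 | c1ccccc1COc1ccc2c(c1)O[C@H](c1ccc(OCc3ccccc3)c(OCc3ccccc3)c1)[C@@H](OC(C)=O)[C@@H]2c1cc2c(cc1OCc1ccccc1)O[C@@H](c1ccc(OCc3ccccc3)c(OCc3ccccc3)c1)C(C(O)=O)=C2
F7 | step 9 | acyl azide of F6 | c1ccccc1COc1ccc2c(c1)O[C@H](c1ccc(OCc3ccccc3)c(OCc3ccccc3)c1)[C@@H](OC(C)=O)[C@@H]2c1cc2c(cc1OCc1ccccc1)O[C@@H](c1ccc(OCc3ccccc3)c(OCc3ccccc3)c1)C(C(=O)N=[N+]=[N-])=C2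
F8 | step 9 | (2S)-3-isocyanato-2H-chromene | c1ccccc1COc1ccc2c(c1)O[C@H](c1ccc(OCc3ccccc3)c(OCc3ccccc3)c1)[C@@H](OC(C)=O)[C@@H]2c1cc2c(cc1OCc1ccccc1)O[C@@H](c1ccc(OCc3ccccc3)c(OCc3ccccc3)c1)C(N=C=O)=C2
F9 | step 9 | (2S)-flavan-3-one of the lower unit, upper 3-O-acetyl | c1ccccc1COc1ccc2c(c1)O[C@H](c1ccc(OCc3ccccc3)c(OCc3ccccc3)c1)[C@@H](OC(C)=O)[C@@H]2c1cc2c(cc1OCc1ccccc1)O[C@@H](c1ccc(OCc3ccccc3)c(OCc3ccccc3)c1)C(=O)C2
F10 | step 9 | 3-O-acetyl derivative of 16 (acetate on the upper unit; lower unit 2S,3S) | c1ccccc1COc1ccc2c(c1)O[C@H](c1ccc(OCc3ccccc3)c(OCc3ccccc3)c1)[C@@H](OC(C)=O)[C@@H]2c1cc2c(cc1OCc1ccccc1)O[C@@H](c1ccc(OCc3ccccc3)c(OCc3ccccc3)c1)[C@@H](O)C2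
F11 | step 10 | (2S)-flavan-3-one of the lower unit, upper 3-hydroxyl free | c1ccccc1COc1ccc2c(c1)O[C@H](c1ccc(OCc3ccccc3)c(OCc3ccccc3)c1)[C@@H](O)[C@@H]2c1cc2c(cc1OCc1ccccc1)O[C@@H](c1ccc(OCc3ccccc3)c(OCc3ccccc3)c1)C(=O)C2
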